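**Retrosynthetic overview**
- The route rests on one feature: the lactone carbonyl C1 sits on C8a between the C8 oxygen and the C4a side chain and, with O2 and the C3 ketone, forms the lactol ring (C1–O2–C3–C4–C4a–C8a) that masks the epimerisable α-aryl ketone at C4.
- Key disconnection: C8a–C1, C1–O2 and O2–C3 are opened together, giving a C8a-bromo keto ester, CO and water; the C3 configuration follows C4 thermodynamically.
- The bromo keto ester comes from a bromo 1,2-diol by C9–O acylation with 2,4-bis(benzyloxy)-5,6-dimethylbenzoic acid (ring B, from 4,5-dimethylresorcinol) and oxidation at C3.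
- C4–C4a and the C4 stereocentre come from a rhodium/BINAP conjugate addition of the arylboronic acid (from 1-bromo-3,5-dimethoxybenzene) to ethyl crotonate, followed by α-hydroxylation, reduction and bromination at C8a.
- Ring order: both benzene rings are bought; the lactol ring is the only ring made, in the key step; hydrogenolysis and chelation-controlled C8 O-demethylation finish the synthesis.

Key step: step 13

Numbering: atom numbers are those of the isochroman-1-one core of the target (C1 lactone carbonyl, O2, C3 lactol carbon, C4, C4a, C5 to C8, C8a); C9 is the CH2O carbon on C3.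
Assumption: (S)-BINAP is taken to deliver the aryl group to the face of ethyl (E)-crotonate that gives the (R)-ester, as it does with phenylboronic acid; if the ortho-methyl group reversed this sense, (R)-BINAP would be used.
Assumption: the (3R) lactol is taken to be the thermodynamically preferred anomer next to a (4S) centre (C4 methyl and C3 hydroxyl trans-diaxial, acyloxymethyl group equatorial).

**Route**

Step 1
Reactants: 1 1-bromo-3,5-dimethoxybenzene
Product: 3 2-bromo-4,6-dimethoxybenzaldehyde, via iminium chloride 2 (not isolated)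
Conditions: POCl3, DMF, 0 → 90 °C; then ice-water
Reagents that add atoms: N,N-dimethylformamide, CN(C)C=O; water, O
Why: Vilsmeier–Haack formylation: the chloroiminium ion attacks the ring carbon next to bromine, which is para to one methoxyl and ortho to the other, in preference to the more crowded carbon between the two methoxyls, and the iminium salt 2 is hydrolysed on work-up.

Step 2
Reactants: 3 2-bromo-4,6-dimethoxybenzaldehyde
Product: 4 1-bromo-3,5-dimethoxy-2-methylbenzene
Conditions: Et3SiH, TFA, CH2Cl2, 0 °C → rt
Reagents that add atoms: none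
Why: Ionic hydrogenation: in TFA the aldehyde and then the benzylic trifluoroacetate ionise to cations stabilised by the ortho and para methoxyls, each of which takes hydride from Et3SiH, so that the formyl group becomes the future C5 methyl while the C–Br bond is untouched.

Step 3
Reactants: 4 1-bromo-3,5-dimethoxy-2-methylbenzene
Product: 7 (3,5-dimethoxy-2-methylphenyl)boronic acid, via aryllithium 5 (not isolated), via lithium aryltriisopropoxyborate 6 (not isolated)
Conditions: n-BuLi, THF, −78 °C; B(OiPr)3, −78 °C → rt; aq. HCl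
Reagents that add atoms: triisopropyl borate, CC(C)OB(OC(C)C)OC(C)C; water, O
Why: Bromine–lithium exchange at −78 °C is faster than any deprotonation, and the aryllithium adds to the borate ester to give an ate complex that aqueous acid hydrolyses to the boronic acid (borylation of an organolithium).

Step 4
Reactants: 7 (3,5-dimethoxy-2-methylphenyl)boronic acid; 8 ethyl (E)-but-2-enoate
Product: 9 ethyl (3R)-3-(3,5-dimethoxy-2-methylphenyl)butanoate
Conditions: Rh(acac)(C2H4)2 (3 mol %), (S)-BINAP (4.5 mol %), 8 (3 equiv), 1,4-dioxane/H2O 10:1, 100 °C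
Reagents that add atoms: none
Why: Hayashi–Miyaura conjugate addition: the aryl group passes from boron to the rhodium BINAP complex, the crotonate inserts into the aryl–rhodium bond through the alkene face left open by the (S)-ligand, which sets the benzylic centre as R (it becomes 4S in the target once C3 carries oxygen and outranks the aryl group), and water protonates the rhodium enolate.

Step 5
Reactants: 9 ethyl (3R)-3-(3,5-dimethoxy-2-methylphenyl)butanoate
Product: 11 ethyl (3S)-3-(3,5-dimethoxy-2-methylphenyl)-2-hydroxybutanoate (both C2 epimers), via potassium enolate 10 (not isolated)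
Conditions: KN(SiMe3)2, THF, −78 °C; 2-(phenylsulfonyl)-3-phenyloxaziridine, −78 °C; aq. NH4Cl
Reagents that add atoms: 2-(phenylsulfonyl)-3-phenyloxaziridine, O=S(=O)(c1ccccc1)N1OC1c1ccccc1
Why: Davis oxidation: the potassium ester enolate attacks the oxaziridine oxygen, and the new carbinol centre (the later C3) may form as both epimers because it is oxidised to the ketone in step 12.

Step 6
Reactants: 11 ethyl (3S)-3-(3,5-dimethoxy-2-methylphenyl)-2-hydroxybutanoate
Product: 12 (3S)-3-(3,5-dimethoxy-2-methylphenyl)butane-1,2-diol (both C2 epimers)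
Conditions: LiAlH4, THF, 0 °C → rt; then H2O
Reagents that add atoms: none
Why: LiAlH4 reduction of the ester to the primary alcohol gives the 1,2-diol without touching the benzylic stereocenter.

Step 7
Reactants: 12 (3S)-3-(3,5-dimethoxy-2-methylphenyl)butane-1,2-diol
Product: 13 (3S)-3-(2-bromo-3,5-dimethoxy-6-methylphenyl)butane-1,2-diol (both C2 epimers)
Conditions: NBS (1.0 equiv), MeCN, 0 °C, dark
Reagents that add atoms: N-bromosuccinimide, BrN1C(=O)CCC1=O
Why: Electrophilic aromatic bromination: the free ring position para to the C6 methoxyl (C8a) is attacked in preference to C7 between the two methoxyls, as is usual for 3,5-dimethoxyalkylbenzenes, and one equivalent of NBS at 0 °C prevents a second bromination.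

Step 8
Reactants: 14 4,5-dimethylbenzene-1,3-diol
Product: 16 2,4-dihydroxy-5,6-dimethylbenzaldehyde, via iminium chloride 15 (not isolated)
Conditions: POCl3, DMF, MeCN, 0 °C → rt; then H2O, 50 °C
Reagents that add atoms: N,N-dimethylformamide, CN(C)C=O; water, O
Why: Vilsmeier–Haack formylation of the resorcinol goes to C6, para to one hydroxyl and ortho to the other, and not to the carbon between the two hydroxyls, which gives the substitution pattern of ring B.

Step 9
Reactants: 16 2,4-dihydroxy-5,6-dimethylbenzaldehyde
Product: 17 2,4-bis(benzyloxy)-5,6-dimethylbenzaldehyde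
Conditions: BnBr, K2CO3, DMF, 60 °C
Reagents that add atoms: benzyl bromide, BrCc1ccccc1
Why: Williamson etherification of both phenols, the hydrogen-bonded ortho one included under these conditions, gives benzyl ethers that survive the oxidations, the acylation and the carbonylation and leave by hydrogenolysis.

Step 10
Reactants: 17 2,4-bis(benzyloxy)-5,6-dimethylbenzaldehyde
Product: 18 2,4-bis(benzyloxy)-5,6-dimethylbenzoic acid
Conditions: NaClO2, NaH2PO4, 2-methylbut-2-ene, t-BuOH/H2O, rt
Reagents that add atoms: sodium chlorite, [Na+].[O-]Cl=O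
Why: Pinnick oxidation turns the aldehyde into the acid, with 2-methylbut-2-ene removing the hypochlorous acid that would otherwise chlorinate the electron-rich ring.

Step 11
Reactants: 18 2,4-bis(benzyloxy)-5,6-dimethylbenzoic acid; 13 (3S)-3-(2-bromo-3,5-dimethoxy-6-methylphenyl)butane-1,2-diol
Product: 20 (3S)-3-(2-bromo-3,5-dimethoxy-6-methylphenyl)-2-hydroxybutyl 2,4-bis(benzyloxy)-5,6-dimethylbenzoate (both C2 epimers), via acid chloride 19 (not isolated)
Conditions: (COCl)2, DMF (cat.), CH2Cl2, 0 °C → rt; then 13, pyridine, DMAP (cat.), CH2Cl2, −20 → 0 °C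
Reagents that add atoms: none
Why: Acylation through the acid chloride with DMAP catalysis: the di-ortho-substituted aroyl group is delivered only to the unhindered primary C9 hydroxyl and the secondary C3 hydroxyl stays free.

Step 12
Reactants: 20 (3S)-3-(2-bromo-3,5-dimethoxy-6-methylphenyl)-2-hydroxybutyl 2,4-bis(benzyloxy)-5,6-dimethylbenzoate
Product: 21 (3S)-3-(2-bromo-3,5-dimethoxy-6-methylphenyl)-2-oxobutyl 2,4-bis(benzyloxy)-5,6-dimethylbenzoate
Conditions: Dess–Martin periodinane, CH2Cl2, 0 °C → rt
Reagents that add atoms: none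
Why: Dess–Martin oxidation converts the C3 carbinol (both epimers) into the ketone under non-basic conditions, so that the α-aryl centre C4 is not enolised.

Step 13
Reactants: 21 (3S)-3-(2-bromo-3,5-dimethoxy-6-methylphenyl)-2-oxobutyl 2,4-bis(benzyloxy)-5,6-dimethylbenzoate
Product: 23 [(3R,4S)-3-hydroxy-6,8-dimethoxy-4,5-dimethyl-1-oxo-3,4-dihydro-1H-isochromen-3-yl]methyl 2,4-bis(benzyloxy)-5,6-dimethylbenzoate, via keto acid 22 (not isolated)
Conditions: Pd(OAc)2 (5 mol %), di(1-adamantyl)-n-butylphosphine (10 mol %), CO (5 bar), KOAc, H2O (10 equiv), 1,4-dioxane, 80 °C; then pH 4 citrate buffer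
Reagents that add atoms: carbon monoxide, [C-]#[O+]; water, O
Why: Zerovalent palladium, formed from Pd(OAc)2 and the bulky electron-rich phosphine, inserts into the C8a–Br bond, CO insertion gives the aroyl complex of divalent palladium (C8a–C1 formed), and acetate or water attacks the aroyl group (C1–O2 formed) to give benzoic acid 22, which stays as its open potassium salt until the acidic work-up. The closest known reaction is the palladium-catalysed hydroxycarbonylation of aryl bromides (Heck carbonylation), followed by the ring–chain tautomerism of 2-(2-oxoalkyl)benzoic acids. On acidification the carboxyl oxygen adds to the C3 ketone in a 6-exo-trig closure (O2–C3 formed), which gives the lactol ring C1–O2–C3–C4–C4a–C8a. C3 is formed reversibly and is set under thermodynamic control by C4: in the half-chair the C4 methyl is pseudoaxial to avoid the peri C5 methyl, the anomeric hydroxyl takes the axial position trans to it and the acyloxymethyl group the equatorial one, which is the (3R,4S) isomer. The step needs capture of the aroylpalladium by water or acetate instead of the enol oxygen (which would give the 4-methylisocoumarin and erase C4) or the C9 enolate carbon (ketone arylation), and this is secured by the weak base KOAc with excess water and by C8a being the only halogenated carbon. Retention at C4 rests on the di-ortho-substituted ring, which cannot become coplanar with a C3–C4 enol and so keeps the C4 hydrogen weakly acidic.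

Step 14
Reactants: 23 [(3R,4S)-3-hydroxy-6,8-dimethoxy-4,5-dimethyl-1-oxo-3,4-dihydro-1H-isochromen-3-yl]methyl 2,4-bis(benzyloxy)-5,6-dimethylbenzoate
Product: 24 [(3R,4S)-3-hydroxy-6,8-dimethoxy-4,5-dimethyl-1-oxo-3,4-dihydro-1H-isochromen-3-yl]methyl 2,4-dihydroxy-5,6-dimethylbenzoate
Conditions: H2 (1 atm), Pd/C (10 % palladium on carbon), EtOAc, rt
Reagents that add atoms: none
Why: Hydrogenolysis of the two aryl benzyl ethers over palladium leaves the lactol, the lactone and the non-benzylic C9 ester untouched, and it is run before the demethylation because MgI2 could also cleave the benzyl ether ortho to the ring B ester carbonyl.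

Step 15
Reactants: 24 [(3R,4S)-3-hydroxy-6,8-dimethoxy-4,5-dimethyl-1-oxo-3,4-dihydro-1H-isochromen-3-yl]methyl 2,4-dihydroxy-5,6-dimethylbenzoate
Product: 25 [(3R,4S)-3,8-dihydroxy-6-methoxy-4,5-dimethyl-1-oxo-3,4-dihydro-1H-isochromen-3-yl]methyl 2,4-dihydroxy-5,6-dimethylbenzoate (CNP0072952.2)
Conditions: MgI2 (diethyl etherate, 4 equiv), THF, 50 °C; then dilute aq. HCl
Reagents that add atoms: none
Why: Chelation-controlled ether cleavage: magnesium bound between the lactone carbonyl and the peri C8 methoxyl activates that methyl group for SN2 attack by iodide, while the C6 methoxyl has no neighbouring carbonyl and stays, and the C4–C5 peri strain of the corresponding isocoumarin disfavours dehydration of the lactol.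

**Compound list**
1 | 1-bromo-3,5-dimethoxybenzene | COc1cc(Br)cc(OC)c1 | starting material
2 | [(2-bromo-4,6-dimethoxyphenyl)methylidene]dimethylammonium chloride | COc1cc(OC)c(C=[N+](C)C)c(Br)c1.[Cl-] | intermediate (not isolated)
3 | 2-bromo-4,6-dimethoxybenzaldehyde | COc1cc(OC)c(C=O)c(Br)c1 | intermediate
4 | 1-bromo-3,5-dimethoxy-2-methylbenzene | COc1cc(OC)c(C)c(Br)c1 | intermediate
5 | (3,5-dimethoxy-2-methylphenyl)lithium | [Li]c1cc(OC)cc(OC)c1C | intermediate (not isolated)
6 | lithium (3,5-dimethoxy-2-methylphenyl)triisopropoxyborate | [Li+].COc1cc(OC)c(C)c(c1)[B-](OC(C)C)(OC(C)C)OC(C)C | intermediate (not isolated)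
7 | (3,5-dimethoxy-2-methylphenyl)boronic acid | COc1cc(OC)c(C)c(c1)B(O)O | intermediate
8 | ethyl (E)-but-2-enoate | C/C=C/C(=O)OCC | starting material
9 | ethyl (3R)-3-(3,5-dimethoxy-2-methylphenyl)butanoate | COc1cc(OC)cc(c1C)[C@H](C)CC(=O)OCC | intermediate
10 | potassium enolate of ester 9 | [K+].COc1cc(OC)cc(c1C)[C@H](C)C=C([O-])OCC | intermediate (not isolated)
11 | ethyl (3S)-3-(3,5-dimethoxy-2-methylphenyl)-2-hydroxybutanoate (both C2 epimers) | COc1cc(OC)cc(c1C)[C@H](C)C(O)C(=O)OCC | intermediate
12 | (3S)-3-(3,5-dimethoxy-2-methylphenyl)butane-1,2-diol (both C2 epimers) | COc1cc(OC)cc(c1C)[C@H](C)C(O)CO | intermediate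
13 | (3S)-3-(2-bromo-3,5-dimethoxy-6-methylphenyl)butane-1,2-diol (both C2 epimers) | COc1cc(OC)c(Br)c(c1C)[C@H](C)C(O)CO | intermediate
14 | 4,5-dimethylbenzene-1,3-diol | Cc1cc(O)cc(O)c1C | starting material
15 | [(2,4-dihydroxy-5,6-dimethylphenyl)methylidene]dimethylammonium chloride | C[N+](C)=Cc1c(O)cc(O)c(C)c1C.[Cl-] | intermediate (not isolated)
16 | 2,4-dihydroxy-5,6-dimethylbenzaldehyde | O=Cc1c(O)cc(O)c(C)c1C | intermediate
17 | 2,4-bis(benzyloxy)-5,6-dimethylbenzaldehyde | O=Cc1c(OCc2ccccc2)cc(OCc2ccccc2)c(C)c1C | intermediate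
18 | 2,4-bis(benzyloxy)-5,6-dimethylbenzoic acid | OC(=O)c1c(OCc2ccccc2)cc(OCc2ccccc2)c(C)c1C | intermediate
19 | 2,4-bis(benzyloxy)-5,6-dimethylbenzoyl chloride | ClC(=O)c1c(OCc2ccccc2)cc(OCc2ccccc2)c(C)c1C | intermediate (not isolated)
20 | (3S)-3-(2-bromo-3,5-dimethoxy-6-methylphenyl)-2-hydroxybutyl 2,4-bis(benzyloxy)-5,6-dimethylbenzoate (both C2 epimers) | COc1cc(OC)c(Br)c(c1C)[C@H](C)C(O)COC(=O)c1c(OCc2ccccc2)cc(OCc2ccccc2)c(C)c1C | intermediate
21 | (3S)-3-(2-bromo-3,5-dimethoxy-6-methylphenyl)-2-oxobutyl 2,4-bis(benzyloxy)-5,6-dimethylbenzoate | COc1cc(OC)c(Br)c(c1C)[C@H](C)C(=O)COC(=O)c1c(OCc2ccccc2)cc(OCc2ccccc2)c(C)c1C | intermediate (key-step precursor)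
22 | 2-[(2S)-4-{[2,4-bis(benzyloxy)-5,6-dimethylbenzoyl]oxy}-3-oxobutan-2-yl]-4,6-dimethoxy-3-methylbenzoic acid | COc1cc(OC)c(C(O)=O)c(c1C)[C@H](C)C(=O)COC(=O)c1c(OCc2ccccc2)cc(OCc2ccccc2)c(C)c1C | intermediate (not isolated)
23 | [(3R,4S)-3-hydroxy-6,8-dimethoxy-4,5-dimethyl-1-oxo-3,4-dihydro-1H-isochromen-3-yl]methyl 2,4-bis(benzyloxy)-5,6-dimethylbenzoate | COc1cc(OC)c2c(c1C)[C@H](C)[C@](O)(COC(=O)c1c(OCc3ccccc3)cc(OCc3ccccc3)c(C)c1C)OC2=O | intermediate (key-step product)
24 | [(3R,4S)-3-hydroxy-6,8-dimethoxy-4,5-dimethyl-1-oxo-3,4-dihydro-1H-isochromen-3-yl]methyl 2,4-dihydroxy-5,6-dimethylbenzoate | COc1cc(OC)c2c(c1C)[C@H](C)[C@](O)(COC(=O)c1c(O)cc(O)c(C)c1C)OC2=O | intermediate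
25 | [(3R,4S)-3,8-dihydroxy-6-methoxy-4,5-dimethyl-1-oxo-3,4-dihydro-1H-isochromen-3-yl]methyl 2,4-dihydroxy-5,6-dimethylbenzoate | COc1cc(O)c2c(c1C)[C@H](C)[C@](O)(COC(=O)c1c(O)cc(O)c(C)c1C)OC2=O | target

**Step count and risks**
Total step count: 15. Longest linear sequence: 12 steps (steps 1 to 7, then 11 to 15); steps 8 to 10 make the ring B acid in a side branch.

Steps most likely to fail:

1. Step 13. Oxidative addition at the hindered, electron-rich C8a–Br bond may be slow under CO, so that enolisation of the ketone (loss of the C4 configuration) or capture of the aroylpalladium by the enol oxygen competes. The fallback sets out from bromo diol 13 and comes back to the route at lactol 23, and brings C1 in by organolithium chemistry before any ketone or aryl ester is present. The diol is protected (2,2-dimethoxypropane, pyridinium p-toluenesulfonate) as the acetonide F1. Bromine–lithium exchange (n-BuLi, THF, −78 °C) gives the aryllithium F2, which is trapped with di-tert-butyl dicarbonate to give the tert-butyl ester acetonide F3. Aqueous AcOH at 40 °C removes the acetonide and gives the diol tert-butyl ester F4, whose hindered tert-butyl ester should resist lactonisation. Acid chloride 19 (pyridine, DMAP) acylates the primary hydroxyl to give the hydroxy diester F5, and Dess–Martin oxidation gives the keto tert-butyl ester F6. TFA in CH2Cl2 at 0 °C cleaves the tert-butyl ester to keto acid 22, which closes to 23.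

2. Step 4. Protodeboronation of the electron-rich, ortho-substituted boronic acid may outrun insertion of the crotonate, and the ortho-methyl group may erode the facial selectivity. The fallback sets out from aryl bromide 4 and comes back at ester 9, and replaces catalyst control by auxiliary control. Mg turnings in THF convert 4 into the arylmagnesium bromide F7. With CuBr·SMe2 (THF, −20 °C) this adds to the crotonyl imide F8 (made from (S)-4-phenyl-1,3-oxazolidin-2-one, n-BuLi and (E)-but-2-enoyl chloride) on the face of the chelated imide away from the phenyl group, to give the conjugate adduct F9 with the (3R) configuration. EtOMgBr in THF/EtOH then exchanges the auxiliary for ethoxide and gives 9.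

3. Step 11. Acyl transfer from the di-ortho-substituted aroyl chloride may be sluggish, so that conversion stays incomplete or forcing conditions bring acylation of the secondary hydroxyl. The fallback sets out from bromo diol 13 and comes back at hydroxy ester 20, and uses the hindered acid as the nucleophile instead of the electrophile. Bu2SnO-catalysed tosylation (TsCl, Et3N, CH2Cl2) of the primary hydroxyl gives the monotosylate F10. The caesium salt of acid 18 (Cs2CO3, DMF, 60 °C) then displaces the tosylate, directly or by opening at its unsubstituted carbon the terminal epoxide F11 that forms in the flask, to give 20.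

Further compounds
F1 | step 13 | (4RS)-4-[(1S)-1-(2-bromo-3,5-dimethoxy-6-methylphenyl)ethyl]-2,2-dimethyl-1,3-dioxolane | COc1cc(OC)c(Br)c(c1C)[C@H](C)C1COC(C)(C)O1
F2 | step 13 | {2-[(1S)-1-(2,2-dimethyl-1,3-dioxolan-4-yl)ethyl]-4,6-dimethoxy-3-methylphenyl}lithium | [Li]c1c(OC)cc(OC)c(C)c1[C@H](C)C1COC(C)(C)O1
F3 | step 13 | tert-butyl 2-[(1S)-1-(2,2-dimethyl-1,3-dioxolan-4-yl)ethyl]-4,6-dimethoxy-3-methylbenzoate | COc1cc(OC)c(C(=O)OC(C)(C)C)c(c1C)[C@H](C)C1COC(C)(C)O1
F4 | step 13 | tert-butyl 2-[(2S)-3,4-dihydroxybutan-2-yl]-4,6-dimethoxy-3-methylbenzoate | COc1cc(OC)c(C(=O)OC(C)(C)C)c(c1C)[C@H](C)C(O)CO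
F5 | step 13 | tert-butyl 2-[(2S)-4-{[2,4-bis(benzyloxy)-5,6-dimethylbenzoyl]oxy}-3-hydroxybutan-2-yl]-4,6-dimethoxy-3-methylbenzoate | COc1cc(OC)c(C(=O)OC(C)(C)C)c(c1C)[C@H](C)C(O)COC(=O)c1c(OCc2ccccc2)cc(OCc2ccccc2)c(C)c1C
F6 | step 13 | tert-butyl 2-[(2S)-4-{[2,4-bis(benzyloxy)-5,6-dimethylbenzoyl]oxy}-3-oxobutan-2-yl]-4,6-dimethoxy-3-methylbenzoate | COc1cc(OC)c(C(=O)OC(C)(C)C)c(c1C)[C@H](C)C(=O)COC(=O)c1c(OCc2ccccc2)cc(OCc2ccccc2)c(C)c1C
F7 | step 4 | (3,5-dimethoxy-2-methylphenyl)magnesium bromide | Br[Mg]c1cc(OC)cc(OC)c1C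
F8 | step 4 | (4S)-3-[(2E)-but-2-enoyl]-4-phenyl-1,3-oxazolidin-2-one | C/C=C/C(=O)N1C(=O)OC[C@@H]1c1ccccc1
F9 | step 4 | (4S)-3-[(3R)-3-(3,5-dimethoxy-2-methylphenyl)butanoyl]-4-phenyl-1,3-oxazolidin-2-one | COc1cc(OC)cc(c1C)[C@H](C)CC(=O)N1C(=O)OC[C@@H]1c1ccccc1
F10 | step 11 | (3S)-3-(2-bromo-3,5-dimethoxy-6-methylphenyl)-2-hydroxybutyl 4-methylbenzenesulfonate | COc1cc(OC)c(Br)c(c1C)[C@H](C)C(O)COS(=O)(=O)c1ccc(C)cc1
F11 | step 11 | 2-[(1S)-1-(2-bromo-3,5-dimethoxy-6-methylphenyl)ethyl]oxirane | COc1cc(OC)c(Br)c(c1C)[C@H](C)C1CO1
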